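## Retrosynthesis

1. The target is the trans-1-aryl-1,2-dihydronaphthalene-2,3-dimethanol. It comes from the 2,3-diester by DIBAL reduction, with the two phenols carried as allyl ethers.
2. Key disconnection: the C1–C8a bond and the C2–H stereocentre. A chiral Brønsted acid protonates the α-carbon of an achiral (E,E)-2,3-bis(arylidene)succinate. The resulting benzylic cation is trapped by the cis-disposed aryl ring. This closes the only new ring and sets both stereocentres in one step. The two ends of the diene are equivalent, so either end can react and the same enantiomer results.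
3. The diene comes from a double Stobbe condensation of 4-allyloxy-3-methoxybenzaldehyde (from vanillin) with diethyl succinate. Each Stobbe step places the aryl group trans to the ester, which is the geometry needed for ring closure.
4. The final step removes the allyl ethers under non-reducing conditions, so the C3=C4 styrenyl alkene survives (no hydrogenolysis).

**Assumptions:**
- The relative configuration is trans, as encoded in the SMILES, and the absolute configuration is (1S,2R).
- The catalyst enantiomer is assumed to be the one that gives (1S,2R).

## Route

**Step 1**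
Reactants: 1 vanillin; 2 allyl bromide
Product: 3 4-(allyloxy)-3-methoxybenzaldehyde
Conditions: K2CO3, DMF, rt, 12 h
Reagents that add atoms: allyl bromide, C=CCBr (compound 2)
Why: Williamson O-alkylation of the phenol. The aldehyde is untouched, and the allyl ether is stable to the later acid and base steps and is removed by Pd(0).

**Step 2**
Reactants: 3; 4 diethyl succinate
Product: 5 (E)-4-[4-(allyloxy)-3-methoxyphenyl]-3-(ethoxycarbonyl)but-3-enoic acid
Conditions: KOtBu (1.1 equiv), tBuOH, reflux, 3 h; then aq. HCl
Reagents that add atoms: diethyl succinate, CCOC(=O)CCC(=O)OCC (compound 4)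
Why: Stobbe condensation through a paraconic lactone followed by E1cB ring opening. This gives the E half-ester, with the aryl group trans to the conjugated CO2Et and cis to CH2CO2H.

**Step 3**
Reactants: 5; 6 iodoethane
Product: 7 diethyl (E)-2-[4-(allyloxy)-3-methoxybenzylidene]succinate
Conditions: EtI, K2CO3, DMF, rt, 6 h
Reagents that add atoms: iodoethane, CCI (compound 6)
Why: Carboxylate O-alkylation (SN2) only. The alkene geometry is retained, and the allyl ether and esters are unaffected.

**Step 4**
Reactants: 7; 3
Product: 8 (2E,3E)-2,3-bis[4-(allyloxy)-3-methoxybenzylidene]succinic acid mono-ethyl ester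
Conditions: KOtBu (1.2 equiv), tBuOH, reflux, 6 h; then aq. HCl
Reagents that add atoms: none beyond numbered reactant 3
Why: A second Stobbe condensation at the activated allylic CH2 (the fulgide-type double Stobbe). The alkoxide lactonises onto the neighbouring ester and E1cB opening gives the (E,E)-bis(arylidene) product, with each aryl trans to its own ester and cis to the other alkene carbon.

**Step 5**
Reactants: 8; 6
Product: 9 diethyl (2E,3E)-2,3-bis[4-(allyloxy)-3-methoxybenzylidene]succinate, the symmetric achiral diene
Conditions: EtI, K2CO3, DMF, rt, 6 h
Reagents that add atoms: iodoethane, CCI (compound 6)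
Why: Carboxylate O-alkylation, as in step 3. This gives the C2-symmetric substrate for the key step.

**Step 6**
Reactants: 9
Product: 10 diethyl (1S,2R)-7-(allyloxy)-1-[4-(allyloxy)-3-methoxyphenyl]-6-methoxy-1,2-dihydronaphthalene-2,3-dicarboxylate
Conditions: IDPi (5 mol%; BINOL-derived imidodiphosphorimidate, enantiomer giving 10), toluene (0.05 M), 4 Å MS, −20 °C to rt, 48 h
Reagents that add atoms: none (cycloisomerisation; 10 is an isomer of 9)
Why: Proposed new method: an enantioselective, proton-initiated cation–arene cyclisation that forms the C1–C8a bond and sets both stereocentres in one step.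
- Mechanism: The α-carbon of each 4-alkoxycinnamate-type alkene is its nucleophilic position, because the ester and the p-alkoxyaryl group form a push–pull system.
- The strong, confined chiral acid protonates one enantiotopic face at that carbon, which sets C2, giving a p-alkoxybenzylic cation paired with the chiral anion.
- The cis-disposed second aryl ring then attacks the cation at its position para to OMe (Friedel–Crafts / Nazarov-type 6-ring closure).
- The ring closes anti to the C2 ester, which gives the trans 1,2-relationship.
- Terminal protonation is disfavoured because it would put a cation α to an ester.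
- Closest known reactions: racemic acid-mediated cyclisation of dibenzylidene succinates to arylnaphthalene or dihydronaphthalene lignan skeletons, and chiral-acid-catalysed protonation/hydroarylation of alkenes.

**Step 7**
Reactants: 10
Product: 11 [(1S,2R)-7-(allyloxy)-1-(4-allyloxy-3-methoxyphenyl)-6-methoxy-3-(hydroxymethyl)-1,2-dihydronaphthalen-2-yl]methanol
Conditions: DIBAL-H (6 equiv), CH2Cl2, −78 °C to 0 °C, 2 h; Rochelle salt work-up
Reagents that add atoms: none
Why: Hydride reduction of both esters to primary alcohols (1,2-reduction). The conditions are non-basic, so C2–H is not epimerised, and the allyl and methyl ethers and the styrenyl alkene are inert.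

**Step 8**
Reactants: 11
Product: 12 target, (1S,2R)-2,3-bis(hydroxymethyl)-1-(4-hydroxy-3-methoxyphenyl)-6-methoxy-1,2-dihydronaphthalen-7-ol
Conditions: Pd(PPh3)4 (5 mol%), K2CO3, MeOH, rt, degassed, 3 h
Reagents that add atoms: none (the allyl groups are lost)
Why: Pd(0)-catalysed deallylation of aryl allyl ethers (π-allyl transfer to methoxide). The free allylic alcohol and the alkene are untouched, and both stereocentres are non-acidic after step 7, so they are not scrambled.

## Compound list

1 | vanillin | COc1cc(C=O)ccc1O | starting material
2 | allyl bromide | C=CCBr | starting material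
3 | 4-(allyloxy)-3-methoxybenzaldehyde | C=CCOc1ccc(C=O)cc1OC | intermediate
4 | diethyl succinate | CCOC(=O)CCC(=O)OCC | starting material
5 | (E)-4-[4-(allyloxy)-3-methoxyphenyl]-3-(ethoxycarbonyl)but-3-enoic acid | C=CCOc1ccc(cc1OC)/C=C(/C(=O)OCC)CC(=O)O | intermediate
6 | iodoethane | CCI | starting material
7 | diethyl (E)-2-[4-(allyloxy)-3-methoxybenzylidene]succinate | C=CCOc1ccc(cc1OC)/C=C(/C(=O)OCC)CC(=O)OCC | intermediate
8 | (2E,3E)-2,3-bis(arylidene)succinic acid mono-ethyl ester | C=CCOc1ccc(cc1OC)/C=C(/C(=O)O)\C(C(=O)OCC)=C/c1ccc(OCC=C)c(OC)c1 | intermediate
9 | diethyl (2E,3E)-2,3-bis[4-(allyloxy)-3-methoxybenzylidene]succinate | C=CCOc1ccc(cc1OC)/C=C(/C(=O)OCC)\C(C(=O)OCC)=C/c1ccc(OCC=C)c(OC)c1 | intermediate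
10 | diethyl (1S,2R)-7-(allyloxy)-1-[4-(allyloxy)-3-methoxyphenyl]-6-methoxy-1,2-dihydronaphthalene-2,3-dicarboxylate | COc1cc([C@H]2c3cc(OCC=C)c(OC)cc3C=C(C(=O)OCC)[C@@H]2C(=O)OCC)ccc1OCC=C | intermediate
11 | (1S,2R)-bis-allyl-protected 2,3-bis(hydroxymethyl)-1,2-dihydronaphthalene | COc1cc([C@H]2c3cc(OCC=C)c(OC)cc3C=C(CO)[C@@H]2CO)ccc1OCC=C | intermediate
12 | (1S,2R)-2,3-bis(hydroxymethyl)-1-(4-hydroxy-3-methoxyphenyl)-6-methoxy-1,2-dihydronaphthalen-7-ol (CID10473569) | COc1cc([C@H]2c3cc(O)c(OC)cc3C=C(CO)[C@@H]2CO)ccc1O | target

## Summary

Total steps: 8. Longest linear sequence: 8 steps (1 → 3 → 5 → 7 → 9 → 10 → 11 → 12; compound 3 is reused in step 4).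

**Three steps most likely to fail:**

1. **Step 6 (proposed new step).** Protonating the ester-deactivated diene may be too slow, and enantiocontrol and trans selectivity are unproven. The product could also aromatise or isomerise to the conjugated 1,4-dihydro compound.
   - Fallback (known chemistry): cyclise 9 with TfOH or BF3·OEt2 to racemic trans 10. Reduce to racemic diol 11, then resolve it by lipase-catalysed acetylation (Amano PS, vinyl acetate) or preparative chiral SFC. Continue with step 8.
2. **Step 4 (second Stobbe).** Yield and (E,E) selectivity of the double condensation may be poor.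
   - Fallback (known chemistry): make ethyl (Z)-2-bromo-3-arylacrylate from aldehyde 3 by HWE with triethyl 2-bromophosphonoacetate. Homocouple it with Ni(cod)2 or Cu (Ullmann-type) with retention of geometry to give 9 directly.
3. **Step 8 (deallylation).** Pd(0) could ionise the allylic alcohol, or the electron-rich dihydronaphthalene diol could oxidise to the naphthalene.
   - Fallback (known chemistry): isomerise the aryl allyl ethers to propenyl ethers with [Ir(cod)(PMePh2)2]PF6. Then cleave them under mild oxidative or acidic conditions (I2/H2O, or OsO4/NaIO4).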